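The bicyclo[3.3.1]nonane core is traced back to a cis-fused hydrindane. The carbocycle C1–C2–C3–C4–C5–C9, which carries the amide, is not closed as a six-membered ring: it grows from a cyclopentane when α-ketol 14 rearranges. The key step exploits the tertiary α-hydroxy ketone C1(OH)–C9(=O) shared by both rings: in its acyloin isomer the carbinol is the ring-fusion carbon and the ketone lies in the cyclohexene. A suprafacial 1,2-shift of the cyclopentane CH2 (C2) turns the fused 5/6 skeleton into the bridged 6/6 skeleton, sets C1 and makes the C9 ketone in one operation. The precursor is assembled by Negishi coupling, directed photooxygenation and a carbonyl-ene cyclisation.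

Key step: step 10

Remark on locants: every carbon keeps, in all intermediates, the number it has in the bicyclo[3.3.1]nonane core of the target (C1 bridgehead carbinol, C2 methylene, C3 N-bearing carbon, C4 O-bearing carbon, C5 bridgehead CH, C6 methoxy-bearing carbon, C7 and C8 epoxide carbons, C9 ketone).
Assumption: compounds 1, 2 and 20 are purchased.

Step 1
Reactants: 1 2-iodocyclohex-2-en-1-one; 2 methyl (2R)-2-[(tert-butoxycarbonyl)amino]-3-iodopropanoate
Product: 4 methyl (2S)-2-[(tert-butoxycarbonyl)amino]-3-(6-oxocyclohex-1-en-1-yl)propanoate, via alkylzinc iodide 3 (not isolated)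
Conditions: 2, Zn dust (TMSCl-activated), DMF, 0 °C → rt; then 1, PdCl2(PPh3)2 (5 mol %), rt
Reagents that add atoms: zinc, [Zn] (retained only in 3)
Why: Zinc inserts into the C–I bond of 2 without touching the ester or the α-stereocentre, and Negishi cross-coupling of the β-amino alkylzinc iodide with alkenyl iodide 1 forms the C2–C9 bond, so that C3 (S) comes from the L-serine-derived building block.

Step 2
Reactants: 4 methyl (2S)-2-[(tert-butoxycarbonyl)amino]-3-(6-oxocyclohex-1-en-1-yl)propanoate
Product: 5 methyl (2S)-2-[(tert-butoxycarbonyl)amino]-3-[(6S)-6-hydroxycyclohex-1-en-1-yl]propanoate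
Conditions: (R)-2-methyl-CBS-oxazaborolidine (10 mol %), catecholborane, toluene, −78 °C
Reagents that add atoms: none
Why: Corey–Bakshi–Shibata reduction adds hydride to one face of the enone carbonyl under catalyst control (the alkenyl side acts as the large group) and sets a temporary C1 carbinol (S) that steers the next step.

Step 3
Reactants: 5 methyl (2S)-2-[(tert-butoxycarbonyl)amino]-3-[(6S)-6-hydroxycyclohex-1-en-1-yl]propanoate
Product: 7 methyl (2S)-2-[(tert-butoxycarbonyl)amino]-3-[(1R,6S)-1,6-dihydroxycyclohex-2-en-1-yl]propanoate, via allylic hydroperoxide 6 (not isolated)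
Conditions: O2, hν (visible), tetraphenylporphyrin (cat.), CH2Cl2, −20 °C; then PPh3, rt
Reagents that add atoms: dioxygen (used as singlet oxygen), O=O
Why: In this hydroxyl-directed Schenck ene reaction the C1 hydroxyl draws singlet oxygen to its own face, oxygen bonds to the adjacent alkene carbon C9 while the ring hydrogen at C6 is abstracted, so the tertiary C9–O bond should form cis to the C1–OH with the alkene moving to C5=C6, and PPh3 reduces the hydroperoxide.

Step 4
Reactants: 7 methyl (2S)-2-[(tert-butoxycarbonyl)amino]-3-[(1R,6S)-1,6-dihydroxycyclohex-2-en-1-yl]propanoate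
Product: 8 methyl (2S)-2-[(tert-butoxycarbonyl)amino]-3-(cis-2,2-dimethyl-3a,6,7,7a-tetrahydro-1,3-benzodioxol-3a-yl)propanoate (acetonide of 7)
Conditions: 2-methoxypropene, PPTS (cat.), CH2Cl2, 0 °C
Reagents that add atoms: 2-methoxypropene, C=C(C)OC
Why: Acetalisation of the cis-1,2-diol masks the tertiary hydroxyl, which would otherwise lactonise or later form a lactol, and keeps C1 at the alcohol level so that no enolisable ketone is present during ring closure.

Step 5
Reactants: 8 acetonide ester
Product: 9 (2S)-2-[(tert-butoxycarbonyl)amino]-3-(cis-2,2-dimethyl-3a,6,7,7a-tetrahydro-1,3-benzodioxol-3a-yl)propanal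
Conditions: DIBAL-H (i-Bu2AlH), toluene, −78 °C; aqueous sodium potassium tartrate
Reagents that add atoms: none
Why: Partial reduction of the N-Boc α-amino ester should stop at the aldehyde because the aluminium hemiacetal is stable at −78 °C, and the α-stereocentre is kept by working cold and using 9 at once.

Step 6
Reactants: 9 acetonide aldehyde
Product: 10 N-Boc cis-hydrindene amino alcohol (C9–O and C5–H cis at the ring fusion; C9/C1 isopropylidenedioxy; C6=C7 alkene; C3–NHBoc on the face of the C9 oxygen; C4–OH on the opposite face)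
Conditions: Me2AlCl (2.2 equiv), CH2Cl2, −78 → 0 °C
Reagents that add atoms: none
Why: In this intramolecular carbonyl-ene reaction the Lewis acid-activated aldehyde carbon C4 bonds to C5 from the face of the tether (which forces the cis ring fusion) while the allylic hydrogen at C7 passes to oxygen, so the alkene moves to C6=C7 and the C4 hydroxyl is left on the side of C6, trans to the NHBoc group.

Step 7
Reactants: 10 N-Boc cis-hydrindene amino alcohol
Product: 12 cis-fused oxazolidinone acetonide (cyclic carbamate across C3–N and C4–O on the face of the C9 oxygen), via mesylate 11 (not isolated)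
Conditions: MsCl, Et3N, CH2Cl2, 0 °C; then DMF, 80 °C
Reagents that add atoms: methanesulfonyl chloride, CS(=O)(=O)Cl (retained only in 11)
Why: The carbamate carbonyl oxygen displaces the trans-mesylate in an intramolecular SN2 reaction with inversion at C4 and the tert-butyl group leaves as 2-methylpropene, giving the cis-fused oxazolidinone that has the C3/C4 configuration of the target and protects both heteroatoms.

Step 8
Reactants: 12 cis-fused oxazolidinone acetonide
Product: 13 oxazolidinone cis-diol (C9–OH and C1–OH)
Conditions: AcOH/H2O (4:1), 45 °C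
Reagents that add atoms: none
Why: Acid hydrolysis removes the isopropylidene acetal while the cyclic carbamate and the alkene are inert.

Step 9
Reactants: 13 oxazolidinone cis-diol
Product: 14 oxazolidinone-fused cis-hydrindenone α-ketol (C9–OH, C1=O, C6=C7; C9–OH, C5–H, C4–O and C3–N all on one face)
Conditions: 2-iodoxybenzoic acid, DMSO, rt
Reagents that add atoms: none
Why: 2-Iodoxybenzoic acid oxidises the secondary C1 alcohol of the 1,2-diol to the ketone without glycol cleavage and cannot touch the tertiary C9 hydroxyl, so the α-ketol is unveiled under neutral conditions that leave the β,γ-alkene in place.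

Step 10
Reactants: 14 oxazolidinone-fused cis-hydrindenone α-ketol
Product: 15 bridged α-ketol (1-hydroxybicyclo[3.3.1]non-6-en-9-one carrying the C3–N/C4–O cyclic carbamate)
Conditions: Me2AlCl (2.5 equiv), toluene, −40 °C → rt
Reagents that add atoms: none
Why: The aluminium alkoxide of the C9 carbinol chelates the C1 carbonyl, and the cyclopentane carbon C2 shifts suprafacially from C9 to C1 while the C9–O bond becomes the new carbonyl (α-ketol or acyloin rearrangement). The closest known reaction type is the acyloin ring expansion of 1-acylcycloalkanols, for example the D-homoannulation of 17-hydroxy-20-oxo steroids. The six-membered ring C1–C2–C3–C4–C5–C9 is closed by this 1,2-alkyl shift, that is by enlargement of the cyclopentane C9–C2–C3–C4–C5 through insertion of C1 and not by an exo or endo cyclisation, and the fused bicycle thereby becomes the bridged bicyclo[3.3.1]nonene. The new stereocentre C1 is controlled by the existing centre C5: C2 stays on the face of the cyclohexenone from which it left C9, the face that also carries C4, so the C1 hydroxyl must point away from the new ring. The step needs migration of C2 and not of the ring bond C9–C5, which the chelate should secure by holding the hydroxyl in the carbonyl plane so that C2 stands almost perpendicular to it while the C9–C5 bond is poorly aligned. It also needs a favourable equilibrium, for which the drive should be the release of strain in the cyclopentane that is cis-fused to the oxazolidinone; the product ketone lies between two bridgeheads, so it can neither enolise nor take its alkene into conjugation.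

Step 11
Reactants: 15 bridged α-ketol
Product: 17 epoxy alcohol (C6–OH and C7–C8 epoxide both exo), via allylic hydroperoxide 16 (not isolated)
Conditions: O2, hν (visible), tetraphenylporphyrin (cat.), Ti(OiPr)4 (0.2 equiv), CH2Cl2, 0 °C
Reagents that add atoms: dioxygen (used as singlet oxygen), O=O
Why: The Schenck ene reaction on the open exo face puts the hydroperoxide on C6 with the hydrogen taken from C8 (the only other allylic hydrogen sits on bridgehead C5 and cannot be used), and the titanium alkoxide then transfers the distal peroxide oxygen to the new C7=C8 alkene on the same face, which should give the cis epoxy alcohol.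

Step 12
Reactants: 17 epoxy alcohol
Product: 18 epoxy methyl ether (C6–OMe)
Conditions: MeI, Ag2O, 4 Å molecular sieves, MeCN, rt, dark
Reagents that add atoms: iodomethane, CI
Why: Purdie methylation etherifies the only secondary hydroxyl (C6) under non-basic conditions that spare the epoxide and the bridgehead tertiary alcohol, the C4 oxygen being held in the carbamate.

Step 13
Reactants: 18 epoxy methyl ether
Product: 19 amino alcohol (3-amino-7,8-epoxy-1,4-dihydroxy-6-methoxybicyclo[3.3.1]nonan-9-one, configured as in 21)
Conditions: Ba(OH)2·8H2O, dioxane/H2O, 60 °C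
Reagents that add atoms: none
Why: Hydroxide opens the cis-fused cyclic carbamate and the carbamic acid loses CO2, freeing the C3 amine and the C4 alcohol, while the ketone has only bridgehead α-carbons and so cannot epimerise or eliminate methanol.

Step 14
Reactants: 19 amino alcohol; 20 (2E)-dodec-2-enoic acid
Product: 21 (2E)-N-[(1S,3S,4R,5S,6S,7S,8S)-7,8-epoxy-1,4-dihydroxy-6-methoxy-9-oxobicyclo[3.3.1]nonan-3-yl]dodec-2-enamide
Conditions: EDC·HCl, HOBt, i-Pr2NEt, CH2Cl2, 0 °C → rt
Reagents that add atoms: none
Why: Carbodiimide-mediated amide coupling should acylate the primary amine selectively over the hindered secondary and tertiary hydroxyls and leaves the (E)-alkene of the acid untouched.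

Compound list
1 | 2-iodocyclohex-2-en-1-one | O=C1CCCC=C1I | starting material
2 | methyl (2R)-2-[(tert-butoxycarbonyl)amino]-3-iodopropanoate (N-Boc-3-iodo-L-alanine methyl ester) | CC(C)(C)OC(=O)N[C@H](C(=O)OC)CI | starting material
3 | [(2R)-2-[(tert-butoxycarbonyl)amino]-3-methoxy-3-oxopropyl]zinc iodide | CC(C)(C)OC(=O)N[C@H](C(=O)OC)C[Zn]I | intermediate
4 | methyl (2S)-2-[(tert-butoxycarbonyl)amino]-3-(6-oxocyclohex-1-en-1-yl)propanoate | CC(C)(C)OC(=O)N[C@H](C(=O)OC)CC1=CCCCC1=O | intermediate
5 | methyl (2S)-2-[(tert-butoxycarbonyl)amino]-3-[(6S)-6-hydroxycyclohex-1-en-1-yl]propanoate | CC(C)(C)OC(=O)N[C@H](C(=O)OC)CC1=CCCC[C@@H]1O | intermediate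
6 | methyl (2S)-2-[(tert-butoxycarbonyl)amino]-3-[(1R,6S)-1-hydroperoxy-6-hydroxycyclohex-2-en-1-yl]propanoate | CC(C)(C)OC(=O)N[C@H](C(=O)OC)C[C@@]1(OO)C=CCC[C@@H]1O | intermediate
7 | methyl (2S)-2-[(tert-butoxycarbonyl)amino]-3-[(1R,6S)-1,6-dihydroxycyclohex-2-en-1-yl]propanoate | CC(C)(C)OC(=O)N[C@H](C(=O)OC)C[C@@]1(O)C=CCC[C@@H]1O | intermediate
8 | methyl (2S)-2-[(tert-butoxycarbonyl)amino]-3-(cis-2,2-dimethyl-3a,6,7,7a-tetrahydro-1,3-benzodioxol-3a-yl)propanoate (acetonide of 7) | CC(C)(C)OC(=O)N[C@H](C(=O)OC)C[C@@]12C=CCC[C@@H]1OC(C)(C)O2 | intermediate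
9 | (2S)-2-[(tert-butoxycarbonyl)amino]-3-(cis-2,2-dimethyl-3a,6,7,7a-tetrahydro-1,3-benzodioxol-3a-yl)propanal | CC(C)(C)OC(=O)N[C@H](C=O)C[C@@]12C=CCC[C@@H]1OC(C)(C)O2 | intermediate
10 | N-Boc cis-hydrindene amino alcohol (C9/C1 acetonide, C6=C7, C5–H cis to C9–O, C3–NHBoc cis to C9–O, C4–OH trans to NHBoc) | CC(C)(C)OC(=O)N[C@H]1C[C@]23OC(C)(C)O[C@H]2CC=C[C@@H]3[C@@H]1O | intermediate
11 | C4 methanesulfonate of 10 | CC(C)(C)OC(=O)N[C@H]1C[C@]23OC(C)(C)O[C@H]2CC=C[C@@H]3[C@@H]1OS(C)(=O)=O | intermediate
12 | cis-fused oxazolidinone acetonide (C4 inverted; C3–N and C4–O on the face of the C9 oxygen) | O=C1N[C@H]2C[C@]34OC(C)(C)O[C@H]3CC=C[C@@H]4[C@H]2O1 | intermediate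
13 | oxazolidinone cis-diol (C9–OH, C1–OH, C6=C7) | O=C1N[C@H]2C[C@]3(O)[C@@H](O)CC=C[C@@H]3[C@H]2O1 | intermediate
14 | oxazolidinone-fused cis-hydrindenone α-ketol (C9–OH, C1=O, C6=C7) | O=C1N[C@H]2C[C@]3(O)C(=O)CC=C[C@@H]3[C@H]2O1 | intermediate
15 | bridged α-ketol: 1-hydroxybicyclo[3.3.1]non-6-en-9-one with C3–N/C4–O cyclic carbamate | O=C1N[C@H]2C[C@@]3(O)C(=O)[C@H](C=CC3)[C@H]2O1 | intermediate
16 | C6 exo-hydroperoxide of the bridged ketol (C7=C8) | O=C1N[C@H]2C[C@@]3(O)C(=O)[C@H]([C@H](OO)C=C3)[C@H]2O1 | intermediate
17 | epoxy alcohol (C6–OH exo, C7–C8 epoxide exo) | O=C1N[C@H]2C[C@@]3(O)C(=O)[C@@H]([C@H]2O1)[C@H](O)[C@@H]1O[C@@H]13 | intermediate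
18 | epoxy methyl ether (C6–OMe) | O=C1N[C@H]2C[C@@]3(O)C(=O)[C@@H]([C@H]2O1)[C@H](OC)[C@@H]1O[C@@H]13 | intermediate
19 | amino alcohol: 3-amino-7,8-epoxy-1,4-dihydroxy-6-methoxybicyclo[3.3.1]nonan-9-one, configured as in 21 | N[C@H]1C[C@@]2(O)C(=O)[C@@H]([C@H]1O)[C@H](OC)[C@@H]1O[C@@H]12 | intermediate
20 | (2E)-dodec-2-enoic acid | CCCCCCCCC/C=C/C(=O)O | starting material
21 | (2E)-N-[(1S,3S,4R,5S,6S,7S,8S)-7,8-epoxy-1,4-dihydroxy-6-methoxy-9-oxobicyclo[3.3.1]nonan-3-yl]dodec-2-enamide | CCCCCCCCC/C=C/C(=O)N[C@H]1C[C@@]2(O)C(=O)[C@@H]([C@H]1O)[C@H](OC)[C@@H]1O[C@@H]12 | target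

Total step count: 14. Longest linear sequence: 14 steps (from 1 and 2 to 21; acid 20 enters in the last step).

Steps most likely to fail

Step 10 (key step). The acyloin equilibrium may stop short of the bridged isomer, or Lewis acid-promoted enolisation towards C8 may move the C6=C7 alkene into conjugation with the C1 ketone before the shift takes place. The fallback keeps the ring expansion but moves the oxygenation of the cyclohexene ahead of it, so that the rearranging ketone has no enolisable hydrogen and base catalysis can be used. It sets out from 14. Photooxygenation (O2, hν, tetraphenylporphyrin) of the β,γ-unsaturated ketone on the convex face should give γ-hydroperoxy enone F1 (oxygen at C6, hydrogen taken from C8), which is reduced in the same flask with PPh3 to γ-hydroxy enone F2. Weitz–Scheffer epoxidation (t-BuOOH, DBU) of the C7=C8 bond on the face of the hydroxyl gives epoxy alcohol F3, and MeI/Ag2O gives epoxy ketone methyl ether F4. The α-ketol rearrangement of F4 with a catalytic base (KOt-Bu or DBU, toluene) then leads to 18, where the route is rejoined.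

Step 6. The α-amino aldehyde may epimerise on the Lewis acid, a cationic intermediate may be captured by chloride, or the 1,2-disubstituted alkene may simply not react. The fallback replaces the ene reaction by an intramolecular Nozaki–Hiyama allylation. It sets out from 8. Allylic bromination (NBS, AIBN, PhCF3, 80 °C) gives allylic bromide F5 (a mixture at the C–Br carbon and of allylic isomers, all of which converge on one allylchromium species). DIBAL-H at −78 °C gives bromo aldehyde F6, and CrCl2 in THF closes the C4–C5 bond through a cyclic transition state with transposition of the alkene to C6=C7. This should give 10, where the route is rejoined.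

Step 13. Hot aqueous base may open the β-hydroxy ketone by retro-aldol cleavage of C4–C5 once the C4 alkoxide is free, and may scramble the acyloin. The fallback activates the carbamate so that it opens at room temperature. It sets out from 18. Boc2O/DMAP gives N-Boc oxazolidinone F7; Cs2CO3 (cat.) in MeOH at rt cleaves the ring carbonyl to N-Boc amino alcohol F8; TFA in CH2Cl2 at 0 °C followed by NaHCO3 gives 19, where the route is rejoined.

Further compounds
F1 | step 10 | oxazolidinone-fused cis-hydrindenone with C9–OH, C1=O, C7=C8 and C6–OOH on the convex face | O=C1N[C@H]2C[C@]3(O)C(=O)C=C[C@@H](OO)[C@@H]3[C@H]2O1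
F2 | step 10 | γ-hydroxy enone corresponding to F1 (C6–OH) | O=C1N[C@H]2C[C@]3(O)C(=O)C=C[C@@H](O)[C@@H]3[C@H]2O1
F3 | step 10 | epoxy alcohol of the hydrindanone series (C7–C8 epoxide and C6–OH on the convex face) | O=C1N[C@H]2C[C@]3(O)C(=O)[C@H]4O[C@H]4[C@@H](O)[C@@H]3[C@H]2O1
F4 | step 10 | methyl ether of F3 (C6–OMe) | O=C1N[C@H]2C[C@]3(O)C(=O)[C@H]4O[C@H]4[C@@H](OC)[C@@H]3[C@H]2O1
F5 | step 6 | allylic bromide of acetonide ester 8 (Br at C7, configuration at that carbon not controlled) | CC(C)(C)OC(=O)N[C@H](C(=O)OC)C[C@@]12C=CC(Br)C[C@@H]1OC(C)(C)O2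
F6 | step 6 | bromo aldehyde corresponding to F5 | CC(C)(C)OC(=O)N[C@H](C=O)C[C@@]12C=CC(Br)C[C@@H]1OC(C)(C)O2
F7 | step 13 | N-Boc derivative of oxazolidinone 18 | O=C1N(C(=O)OC(C)(C)C)[C@H]2C[C@@]3(O)C(=O)[C@@H]([C@H]2O1)[C@H](OC)[C@@H]1O[C@@H]13
F8 | step 13 | N-Boc derivative of amino alcohol 19 | CC(C)(C)OC(=O)N[C@H]1C[C@@]2(O)C(=O)[C@@H]([C@H]1O)[C@H](OC)[C@@H]1O[C@@H]12
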